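## The problem

Target 18 is a monocyclic oxolane, numbered here O1, C2 (3,4-dihydroxyphenyl), C3 (hydroxymethyl carbon C6), C4 (tertiary hydroxyl and benzylic carbon C7 of the 3,4-dimethoxybenzyl group) and C5. In this numbering it is (2R,3R,4R), and the C2 aryl group, the C3 CH2OH group and the C4 hydroxyl all lie on one face of the ring. The ring is easy to close; the difficulty is three contiguous stereocentres, one of them a fully substituted carbinol whose oxygen sits on the more hindered face, cis to both neighbours. An oxidant that attacks an sp2 C4 from the open face would place oxygen trans to C6, so the C4–O bond has to be made by a reagent held on the C3 substituent; C3 can then control C4, provided C6 carries a free hydroxyl at that stage. C2 and C3 cannot be set by equilibration, because the 2,3-trans arrangement is the more stable one. They have to be fixed as a syn pair in an open-chain C–C bond formation, with the absolute configuration coming from one reagent-controlled event. Three features limit the conditions: C2 is a benzylic ether carbon para to an oxygen substituent, so it ionises under acid and can be hydrogenolysed; the free catechol is easily oxidised and must be unveiled last; and the two oxygenated rings must be kept distinct. The plan exploits the array O–C6–C3–C4=C7 of a benzylidene precursor: the C6 hydroxyl is homoallylic to the C4=C7 bond and lies on the face where the C4 oxygen is wanted. Because C7 is benzylic and C4 is not, the C7–O bond of a C4/C7 oxirane is the one lost on hydrogenolysis, under the conditions that also free a benzyl-protected catechol.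

## Retrosynthesis

**18 ⇒ 17.** The C7–H bond and the two phenolic O–H bonds of 18 are exchanged for the C7–O bond of an oxirane and for two benzyl ethers. An oxirane is preferred to a late hydration or dihydroxylation because it is the C4–O precursor that a hydroxyl-directed oxidant makes directly, and its extra C7–O bond is benzylic while the wanted C4–O bond is not. Compound 17 has the same skeleton as 18 but no free catechol. The forward step must cleave a strained benzylic C–O bond and two benzyl ethers and leave the slower cyclic benzylic bond C2–O1 alone.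

**17 ⇒ 16.** Both C–O bonds of the oxirane are cut, giving the E-benzylidene alcohol 16. Two neighbouring cuts were weighed. Adding a benzyl nucleophile to a C4 ketone would also put oxygen on the crowded face, but the ketone is flanked by an epimerisable C3. Osmylation or peracid oxidation of 16 would attack the open face and give the C4 epimer. Compound 16 has one ring and two stereocentres fewer than 17. The forward reaction must deliver oxygen from the C6 hydroxyl to the alkene face that this group occupies.

**16 ⇒ 15 ⇒ 14.** Desilylation links 16 to the silyl ether 15. In 15 the C4–C5 bond (with the C7–H bond) is cut to give the acyclic phenylselanylmethyl ether 14. A 5-exo-dig attack of an alkoxymethyl radical leaves C2–O and C3 untouched. Closure at C2–O1 would pass through a stabilised benzylic cation and lose the cis relationship, and a radical centred on C3 tends to close to the 2,3-trans ring. Compound 14 has no ring and only the two CH stereocentres. The radical must add to the alkyne carbon remote from the aryl group faster than it is reduced.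

**14 ⇒ 12 + 13.** The O1–C5 bond is cut; C5 arrives as chloromethyl phenyl selenide 13 on the alkoxide of homopropargylic alcohol 12. A one-carbon O,Se-acetal is the shortest radical precursor that turns a secondary alcohol into an oxolane. It requires a silyl group on O6 that does not migrate to the neighbouring alkoxide, hence triisopropylsilyl.

**12 ⇒ 10 + 11.** The C7–aryl bond is cut (Sonogashira coupling), giving terminal alkyne 10 and 4-iodo-1,2-dimethoxybenzene 11. Making this cut after the stereocentres are set keeps the propargylation reagent a simple terminal allenylstannane and brings in the second aryl ring already differentiated from the first.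

**10 ⇒ 8 + 9.** The C2–C3 bond is cut between 3,4-bis(benzyloxy)benzaldehyde 9 and allenylstannane 8. This is the one bond whose formation creates both CH stereocentres at once. An aldol construction would have to turn a carbonyl group next to C3 into the alkyne, and allenylmetal reagents that react through cyclic transition states give the anti pair. The forward step must be syn-selective and anti with respect to tin.

**8 ⇒ 7 ⇒ 6.** The C–Sn bond is cut: 8 comes from propargylic mesylate 7 by anti SN2' displacement, and 7 from the (R)-carbinol 6. The axial chirality of 8 is thereby traced back to one carbinol centre.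

**6 ⇒ 5 ⇒ 4 ⇒ 3 ⇒ 1 + 2.** The carbinol C–H bond is cut back to ynone 4; asymmetric transfer hydrogenation gives 5, whose alkynyl silyl group is removed in the same flask. Ynone 4 comes by oxidation from the racemic adduct 3 of (triisopropylsilyloxy)acetaldehyde 1 and lithium (trimethylsilyl)acetylide 2. Catalytic reduction was preferred to a resolution of 3, which would discard half the material.

## Roads not taken

**Alternative 1:** Paternò–Büchi photocycloaddition.
- **Cut:** C2–C3 and a temporary bond from the aldehyde oxygen to the future C6.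
- **Forward step:** excited 3,4-bis(pivaloyloxy)benzaldehyde A2 adds to the unsubstituted double bond of 3-(3,4-dimethoxybenzyl)furan A1 to give the exo, cis-fused oxetane A3.
- **Merits:** two very simple pieces are joined in one step, and the bicyclic shape fixes the 2,3-cis relationship. Oxidation of the remaining enol ether on the convex face would then place the C4 oxygen cis as well. In speed to the skeleton and in relative stereocontrol this road is better than the chosen one.
- **Weak points:** the photoreaction has no source of absolute configuration, so a resolution is needed. The two furan double bonds must be told apart. The acyloxy groups are needed to keep the aldehyde's reactive n,π* state and must later be exchanged. The future C6 emerges as an acetal carbon bonded to both oxygens, so the ring oxygen has to be moved from C6 to C5 by hydrolysis, selective lactol formation and two reductions, partly under acid at the ionisable C2.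
- **Comparison:** the chosen plan needs more steps to reach the carbon skeleton. Against that it fixes the absolute configuration in step 3 and never exposes C2 to acid.

**Alternative 2:** conjunctive cross-coupling.
- **Cut:** C4–C5 and C7–aryl in one operation.
- **Forward step:** the ate complex of alkenyl boronic ester A4 and Grignard reagent A5 reacts with aryl triflate A6 under Pd(OAc)2/MandyPhos; the silylmethyl group shifts from boron to C4 while the aryl group bonds to C7, giving tertiary boronic ester A7. Oxidation of the C–B bond with retention, Tamao–Fleming oxidation of the silyl arm and etherification between O(C2) and C5 would follow.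
- **Merits:** it is convergent, C4 is set by a catalyst, and no sensitive oxirane is involved. In convergence it is equal to or better than the chosen plan.
- **Weak points:** A4 is a 1,1-disubstituted alkenyl boronate with a stereocentre next to the migration terminus, so the 1,2-shift is hindered and the catalyst may work with or against the substrate. Three kinds of protecting group are carried, and three further operations separate A7 from the ring.
- **Comparison:** the chosen plan controls C4 by intramolecular delivery that does not depend on a catalyst–substrate match, and reaches the target two steps after the key precursor.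

**Alternative 3:** cobalt [4+2] benzannulation.
- **Cut:** the catechol ring itself.
- **Forward step:** under CoBr2(dppe)/Zn/ZnI2 the ethynyl group of oxolane A8 and diene A9 combine to a cyclohexa-1,4-diene, which DDQ aromatises to the tris-silyl ether A10.
- **Merits:** the electron-rich ring that makes C2 acid-labile and hydrogenolysis-prone is absent until the end, and the final deprotection is a mild desilylation. In this respect it is better than the chosen plan.
- **Weak points:** the step solves none of the stereochemical problems. A8 already holds all three stereocentres, which would have to be built on a substrate lacking the aryl aldehyde that makes the C2–C3 bond easy. DDQ must spare a dimethoxybenzyl group, and the diene is hydrolytically fragile.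
- **Comparison:** the chosen plan uses the aryl aldehyde to build C2–C3 and limits the risk at C2 by avoiding acid and by a neutral, low-pressure hydrogenolysis.

Key step: step 11

Assumption: the vinyl radical formed in step 9 is taken to accept hydrogen on its C5 side, so the benzylidene compounds are written as E isomers (aryl group syn to C3); a Z isomer would pass through the same steps because C7 ends as a methylene group, and chloromethyl phenyl selenide 13 is treated as a purchasable, known reagent.

## Route

Step 1
Reactants: 1 (triisopropylsilyloxy)acetaldehyde; 2 lithium (trimethylsilyl)acetylide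
Product: 3 rac-4-(trimethylsilyl)-1-(triisopropylsilyloxy)but-3-yn-2-ol
Conditions: THF, −78 °C; then H2O
Reagents that add atoms: none
Why: 1,2-Addition of a lithium acetylide to an aldehyde; the carbinol centre is formed racemic and is erased in step 2.

Step 2
Reactants: 3 rac-4-(trimethylsilyl)-1-(triisopropylsilyloxy)but-3-yn-2-ol
Product: 4 4-(trimethylsilyl)-1-(triisopropylsilyloxy)but-3-yn-2-one
Conditions: Dess–Martin periodinane, CH2Cl2, 0 °C to rt
Reagents that add atoms: none
Why: Dess–Martin oxidation of a propargylic alcohol under near-neutral conditions should leave both silyl groups in place and give the ynone needed for asymmetric reduction.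

Step 3
Reactants: 4 4-(trimethylsilyl)-1-(triisopropylsilyloxy)but-3-yn-2-one
Product: 6 (R)-1-(triisopropylsilyloxy)but-3-yn-2-ol, via (R)-TMS-alkynyl carbinol 5 (not isolated)
Conditions: RuCl[(S,S)-TsDPEN](p-cymene) (1 mol%), i-PrOH, rt; then K2CO3 (cat.), MeOH, rt
Reagents that add atoms: none
Why: Noyori asymmetric transfer hydrogenation of an alkynyl ketone, in which the alkyne plays the part of the aryl group of an aryl ketone, so the (S,S) catalyst should give the R carbinol (R because CH2OSi outranks the alkyne; the enantiomeric catalyst is used if the sense proves opposite); methanolysis then removes only the alkynyl silyl group.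

Step 4
Reactants: 6 (R)-1-(triisopropylsilyloxy)but-3-yn-2-ol
Product: 7 (R)-1-(triisopropylsilyloxy)but-3-yn-2-yl methanesulfonate
Conditions: MsCl, Et3N, CH2Cl2, −78 to 0 °C
Reagents that add atoms: methanesulfonyl chloride, CS(=O)(=O)Cl
Why: O-Sulfonylation; no bond to the stereocentre is broken, so the R configuration is kept.

Step 5
Reactants: 7 (R)-1-(triisopropylsilyloxy)but-3-yn-2-yl methanesulfonate
Product: 8 (aR)-tributyl[4-(triisopropylsilyloxy)buta-1,2-dien-1-yl]stannane
Conditions: Bu3SnH, LDA, THF, 0 °C; CuBr·SMe2, −78 °C; then 7, −78 °C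
Reagents that add atoms: tributyltin hydride, CCCC[SnH](CCCC)CCCC
Why: Anti SN2' displacement of a propargylic mesylate by a stannylcopper reagent; tin enters the alkyne terminus opposite the leaving group, so the carbinol configuration is transferred to the allene axis.

Step 6
Reactants: 8 (aR)-tributyl[4-(triisopropylsilyloxy)buta-1,2-dien-1-yl]stannane; 9 3,4-bis(benzyloxy)benzaldehyde
Product: 10 (1R,2R)-1-[3,4-bis(benzyloxy)phenyl]-2-[(triisopropylsilyloxy)methyl]but-3-yn-1-ol
Conditions: BF3·OEt2, CH2Cl2, −78 °C
Reagents that add atoms: none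
Why: Lewis acid-promoted SE2' addition of an allenylstannane to an aldehyde (propargylation); attack anti to tin fixes C3 from the allene axis (net retention from 6), and the open antiperiplanar transition state gives the syn pair, which fixes C2.

Step 7
Reactants: 10 (1R,2R)-1-[3,4-bis(benzyloxy)phenyl]-2-[(triisopropylsilyloxy)methyl]but-3-yn-1-ol; 11 4-iodo-1,2-dimethoxybenzene
Product: 12 (1R,2R)-1-[3,4-bis(benzyloxy)phenyl]-4-(3,4-dimethoxyphenyl)-2-[(triisopropylsilyloxy)methyl]but-3-yn-1-ol
Conditions: Pd(PPh3)2Cl2 (cat.), CuI (cat.), Et3N, THF, rt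
Reagents that add atoms: none
Why: Sonogashira coupling of a terminal alkyne with an electron-rich aryl iodide; the free secondary alcohol and both stereocentres are spectators.

Step 8
Reactants: 12 (1R,2R)-1-[3,4-bis(benzyloxy)phenyl]-4-(3,4-dimethoxyphenyl)-2-[(triisopropylsilyloxy)methyl]but-3-yn-1-ol; 13 chloromethyl phenyl selenide
Product: 14 {[(1R,2R)-1-[3,4-bis(benzyloxy)phenyl]-4-(3,4-dimethoxyphenyl)-2-[(triisopropylsilyloxy)methyl]but-3-yn-1-yl]oxy}methyl phenyl selenide
Conditions: NaH, NaI (cat.), THF, 0 °C to rt
Reagents that add atoms: none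
Why: Williamson-type O-alkylation of a sodium alkoxide with an α-chloro selenide; the C2–O bond is not broken, and the bulky triisopropylsilyl group should resist O-to-O migration.

Step 9
Reactants: 14 {[(1R,2R)-1-[3,4-bis(benzyloxy)phenyl]-4-(3,4-dimethoxyphenyl)-2-[(triisopropylsilyloxy)methyl]but-3-yn-1-yl]oxy}methyl phenyl selenide
Product: 15 (2R,3R,4E)-2-[3,4-bis(benzyloxy)phenyl]-4-(3,4-dimethoxybenzylidene)-3-[(triisopropylsilyloxy)methyl]oxolane
Conditions: Bu3SnH (syringe pump), AIBN (cat.), PhH, 80 °C
Reagents that add atoms: none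
Why: Tin hydride-mediated radical cyclisation: selenium abstraction gives a nucleophilic alkoxymethyl radical that closes 5-exo-dig onto the alkyne carbon remote from the aryl group, and the linear α-aryl vinyl radical should take hydrogen from its less hindered C5 side to give the E alkene; C2 and C3 are untouched.

Step 10
Reactants: 15 (2R,3R,4E)-2-[3,4-bis(benzyloxy)phenyl]-4-(3,4-dimethoxybenzylidene)-3-[(triisopropylsilyloxy)methyl]oxolane
Product: 16 [(2R,3R,4E)-2-[3,4-bis(benzyloxy)phenyl]-4-(3,4-dimethoxybenzylidene)oxolan-3-yl]methanol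
Conditions: TBAF, THF, 0 °C to rt
Reagents that add atoms: none
Why: Fluoride cleavage of a primary silyl ether under non-acidic conditions, which spares the ionisable C2 and frees the directing hydroxyl.

Step 11
Reactants: 16 [(2R,3R,4E)-2-[3,4-bis(benzyloxy)phenyl]-4-(3,4-dimethoxybenzylidene)oxolan-3-yl]methanol
Product: 17 [(2R,3R,6R,7R)-6-[3,4-bis(benzyloxy)phenyl]-2-(3,4-dimethoxyphenyl)-1,5-dioxaspiro[2.4]heptan-7-yl]methanol (oxirane oxygen cis to the CH2OH group)
Conditions: VO(acac)2 (5 mol%), t-BuOOH (decane), CH2Cl2, 0 °C
Reagents that add atoms: tert-butyl hydroperoxide, CC(C)(C)OO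
Why: t-BuOOH oxidises VO(acac)2 to a pentavalent vanadate that binds the C6 alkoxide and a tert-butylperoxide ligand, and the bound peroxide passes its proximal oxygen to the C4=C7 π bond inside this chelate; this is the vanadium-catalysed hydroxyl-directed epoxidation of a homoallylic alcohol, a known reaction type. The oxirane closes by concerted oxygen-atom transfer, both C–O bonds forming on one face as a spiro three-membered ring on C4, not by a stepwise exo or endo closure. C4 is controlled by C3, because the tether O–C6–C3 reaches only the alkene face that carries C6, which is also the face of the C2 aryl group and the one that untethered oxidants would avoid. C7 is set stereospecifically by the E geometry through syn addition and is deleted in step 12. The step needs π-facial selectivity, secured by coordination to the C6 hydroxyl, and chemoselectivity for the alkene over the electron-rich rings and benzyl ethers, secured by the low reactivity of the vanadium peroxide towards unbound π systems at 0 °C. The oxirane oxygen and C6 lie on the same face while C7 points to the other, so opening at C7 by the C6 hydroxyl would need a trans-fused dioxabicyclo[3.3.0]octane and should not compete. The product is kept from acid and taken on promptly.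

Step 12
Reactants: 17 [(2R,3R,6R,7R)-6-[3,4-bis(benzyloxy)phenyl]-2-(3,4-dimethoxyphenyl)-1,5-dioxaspiro[2.4]heptan-7-yl]methanol
Product: 18 (3R,4R,5R)-5-(3,4-dihydroxyphenyl)-3-(3,4-dimethoxybenzyl)-4-(hydroxymethyl)oxolan-3-ol
Conditions: H2 (1 atm), Pd/C, EtOAc–EtOH, rt
Reagents that add atoms: none
Why: Palladium-catalysed hydrogenolysis cleaves the strained benzylic C7–O bond of the aryl oxirane and both benzyl ethers; the C4–O bond is not benzylic, so the carbinol configuration set in step 11 is kept, and the slower cyclic C2–O1 bond is spared by stopping at the calculated hydrogen uptake.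

## Compound list

1 | (triisopropylsilyloxy)acetaldehyde | O=CCO[Si](C(C)C)(C(C)C)C(C)C | starting material
2 | lithium (trimethylsilyl)acetylide | [Li]C#C[Si](C)(C)C | starting material
3 | rac-4-(trimethylsilyl)-1-(triisopropylsilyloxy)but-3-yn-2-ol | C[Si](C)(C)C#CC(O)CO[Si](C(C)C)(C(C)C)C(C)C | intermediate
4 | 4-(trimethylsilyl)-1-(triisopropylsilyloxy)but-3-yn-2-one | C[Si](C)(C)C#CC(=O)CO[Si](C(C)C)(C(C)C)C(C)C | intermediate
5 | (R)-4-(trimethylsilyl)-1-(triisopropylsilyloxy)but-3-yn-2-ol | C[Si](C)(C)C#C[C@@H](O)CO[Si](C(C)C)(C(C)C)C(C)C | intermediate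
6 | (R)-1-(triisopropylsilyloxy)but-3-yn-2-ol | C#C[C@@H](O)CO[Si](C(C)C)(C(C)C)C(C)C | intermediate
7 | (R)-1-(triisopropylsilyloxy)but-3-yn-2-yl methanesulfonate | C#C[C@@H](OS(C)(=O)=O)CO[Si](C(C)C)(C(C)C)C(C)C | intermediate
8 | (aR)-tributyl[4-(triisopropylsilyloxy)buta-1,2-dien-1-yl]stannane (M helicity) | [H]C([Sn](CCCC)(CCCC)CCCC)=[C@@]=C([H])CO[Si](C(C)C)(C(C)C)C(C)C | intermediate
9 | 3,4-bis(benzyloxy)benzaldehyde | O=Cc1ccc(OCc2ccccc2)c(OCc2ccccc2)c1 | starting material
10 | (1R,2R)-1-[3,4-bis(benzyloxy)phenyl]-2-[(triisopropylsilyloxy)methyl]but-3-yn-1-ol | O[C@@H](c1ccc(OCc2ccccc2)c(OCc2ccccc2)c1)[C@H](C#C)CO[Si](C(C)C)(C(C)C)C(C)C | intermediate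
11 | 4-iodo-1,2-dimethoxybenzene | COc1ccc(I)cc1OC | starting material
12 | (1R,2R)-1-[3,4-bis(benzyloxy)phenyl]-4-(3,4-dimethoxyphenyl)-2-[(triisopropylsilyloxy)methyl]but-3-yn-1-ol | O[C@@H](c1ccc(OCc2ccccc2)c(OCc2ccccc2)c1)[C@H](C#Cc1ccc(OC)c(OC)c1)CO[Si](C(C)C)(C(C)C)C(C)C | intermediate
13 | chloromethyl phenyl selenide | ClC[Se]c1ccccc1 | starting material
14 | {[(1R,2R)-1-[3,4-bis(benzyloxy)phenyl]-4-(3,4-dimethoxyphenyl)-2-[(triisopropylsilyloxy)methyl]but-3-yn-1-yl]oxy}methyl phenyl selenide | c1ccccc1[Se]CO[C@@H](c1ccc(OCc2ccccc2)c(OCc2ccccc2)c1)[C@H](C#Cc1ccc(OC)c(OC)c1)CO[Si](C(C)C)(C(C)C)C(C)C | intermediate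
15 | (2R,3R,4E)-2-[3,4-bis(benzyloxy)phenyl]-4-(3,4-dimethoxybenzylidene)-3-[(triisopropylsilyloxy)methyl]oxolane | COc1ccc(/C=C2/CO[C@@H](c3ccc(OCc4ccccc4)c(OCc4ccccc4)c3)[C@H]2CO[Si](C(C)C)(C(C)C)C(C)C)cc1OC | intermediate
16 | [(2R,3R,4E)-2-[3,4-bis(benzyloxy)phenyl]-4-(3,4-dimethoxybenzylidene)oxolan-3-yl]methanol | COc1ccc(/C=C2/CO[C@@H](c3ccc(OCc4ccccc4)c(OCc4ccccc4)c3)[C@H]2CO)cc1OC | intermediate
17 | [(2R,3R,6R,7R)-6-[3,4-bis(benzyloxy)phenyl]-2-(3,4-dimethoxyphenyl)-1,5-dioxaspiro[2.4]heptan-7-yl]methanol | COc1ccc([C@H]2O[C@]23CO[C@@H](c4ccc(OCc5ccccc5)c(OCc5ccccc5)c4)[C@H]3CO)cc1OC | intermediate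
18 | (3R,4R,5R)-5-(3,4-dihydroxyphenyl)-3-(3,4-dimethoxybenzyl)-4-(hydroxymethyl)oxolan-3-ol | COc1ccc(C[C@]2(O)CO[C@@H](c3ccc(O)c(O)c3)[C@H]2CO)cc1OC | target

## Step count and least certain steps

Total steps: 12. Longest linear sequence: 12 steps (1 to 18); compounds 2, 9, 11 and 13 enter as purchased partners.

**Step 11 (key step).** The electron-rich benzylic oxirane may open or rearrange at C7 (solvolysis or a Meinwald-type shift) on the Lewis-acidic vanadium centre before it can be taken on. Oxygen delivery may also be incomplete if the aryl group syn to C3 crowds the chelate. The fallback sets out from 15 and comes back at 18. The exocyclic alkene of 15 is cleaved (OsO4 cat., NMO; then NaIO4) to the ketone (4R,5R)-5-[3,4-bis(benzyloxy)phenyl]-4-[(triisopropylsilyloxy)methyl]oxolan-3-one F1. 3,4-Dimethoxybenzylmagnesium chloride with CeCl3 at −78 °C should add to the carbonyl face opposite the C2 and C3 substituents, leaving the new hydroxyl on the crowded face, to give the tertiary alcohol (3R,4R,5R)-5-[3,4-bis(benzyloxy)phenyl]-3-(3,4-dimethoxybenzyl)-4-[(triisopropylsilyloxy)methyl]oxolan-3-ol F2. Hydrogenolysis (H2, Pd/C) gives the catechol silyl ether (3R,4R,5R)-5-(3,4-dihydroxyphenyl)-3-(3,4-dimethoxybenzyl)-4-[(triisopropylsilyloxy)methyl]oxolan-3-ol F3, and TBAF buffered with AcOH gives 18. This reserve gives up the directed oxidation and has to cope with an epimerisable C3 next to the ketone.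

**Step 6.** Erosion of syn selectivity in the open transition state with an aromatic aldehyde, or ionisation of the BF3-bound benzylic alkoxide of the electron-rich ring, would lower the diastereomeric purity of 10. The fallback sets out from 9 and comes back at 10.
- An Evans syn-aldol reaction of 9 with the dibutylboron enolate of (R)-4-benzyl-3-[3-(triisopropylsilyloxy)propanoyl]oxazolidin-2-one (Bu2BOTf, i-Pr2NEt) gives the adduct (R)-4-benzyl-3-{(2R,3R)-3-[3,4-bis(benzyloxy)phenyl]-3-hydroxy-2-[(triisopropylsilyloxy)methyl]propanoyl}oxazolidin-2-one F4.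
- TESOTf and 2,6-lutidine give its triethylsilyl ether F5.
- LiBH4 removes the auxiliary to give (2R,3R)-3-[3,4-bis(benzyloxy)phenyl]-3-(triethylsilyloxy)-2-[(triisopropylsilyloxy)methyl]propan-1-ol F6.
- Dess–Martin oxidation gives the aldehyde (2R,3R)-3-[3,4-bis(benzyloxy)phenyl]-3-(triethylsilyloxy)-2-[(triisopropylsilyloxy)methyl]propanal F7.
- Ohira–Bestmann homologation (dimethyl (1-diazo-2-oxopropyl)phosphonate, K2CO3, MeOH) gives the alkyne (1R,2R)-1-[3,4-bis(benzyloxy)phenyl]-1-(triethylsilyloxy)-2-[(triisopropylsilyloxy)methyl]but-3-yne F8.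
- HF·pyridine buffered with pyridine removes the triethylsilyl group to give 10.

The sequence is longer, and its weak point is epimerisation at the α-carbon of F7.

**Step 9.** Stannyl radical addition to the aryl alkyne and reduction of the alkoxymethyl radical before ring closure compete with cyclisation. Hydrogen transfer to both sides of the vinyl radical would give a mixture of alkene isomers, which is tolerable. The fallback sets out from 12 and comes back at 15, bypassing step 8 as well. Nickel-catalysed reductive coupling of the alkyne of 12 with paraformaldehyde (Ni(cod)2, the N-heterocyclic carbene IMes, Et3SiH) forms the C4–C5 bond at the alkyne carbon remote from the aryl group by syn addition. It gives the allylic silyl ether (1R,2R,3E)-1-[3,4-bis(benzyloxy)phenyl]-4-(3,4-dimethoxyphenyl)-3-[(triethylsilyloxy)methyl]-2-[(triisopropylsilyloxy)methyl]but-3-en-1-ol F9. Buffered HF·pyridine gives the diol (2E,3R,4R)-4-[3,4-bis(benzyloxy)phenyl]-2-(3,4-dimethoxybenzylidene)-3-[(triisopropylsilyloxy)methyl]butane-1,4-diol F10. Mitsunobu cyclodehydration (PPh3, DIAD) activates the primary allylic hydroxyl, leaves the C2–O bond intact and closes O1–C5 to give 15.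

**Step 12.** Continued hydrogenolysis at the benzylic C2–O1 bond once the catechol is free, or palladium-mediated isomerisation of the oxirane to a carbonyl compound, would divert material. The fallback sets out from 17 and comes back at 18, separating the two reductions. Cp2TiCl (trivalent titanium, made from Cp2TiCl2 and Zn) with 1,4-cyclohexadiene opens the oxirane homolytically at C7, and the benzylic radical is reduced to a methylene group. This gives the dibenzyl ether (3R,4R,5R)-5-[3,4-bis(benzyloxy)phenyl]-3-(3,4-dimethoxybenzyl)-4-(hydroxymethyl)oxolan-3-ol F11. Catalytic transfer hydrogenolysis (Pd/C, 1,4-cyclohexadiene, EtOH) then removes the two benzyl groups under hydrogen-poor conditions to give 18.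

## Further compounds

F1 | step 11 | (4R,5R)-5-[3,4-bis(benzyloxy)phenyl]-4-[(triisopropylsilyloxy)methyl]oxolan-3-one | O=C1CO[C@@H](c2ccc(OCc3ccccc3)c(OCc3ccccc3)c2)[C@H]1CO[Si](C(C)C)(C(C)C)C(C)C
F2 | step 11 | (3R,4R,5R)-5-[3,4-bis(benzyloxy)phenyl]-3-(3,4-dimethoxybenzyl)-4-[(triisopropylsilyloxy)methyl]oxolan-3-ol | COc1ccc(C[C@]2(O)CO[C@@H](c3ccc(OCc4ccccc4)c(OCc4ccccc4)c3)[C@H]2CO[Si](C(C)C)(C(C)C)C(C)C)cc1OC
F3 | step 11 | (3R,4R,5R)-5-(3,4-dihydroxyphenyl)-3-(3,4-dimethoxybenzyl)-4-[(triisopropylsilyloxy)methyl]oxolan-3-ol | COc1ccc(C[C@]2(O)CO[C@@H](c3ccc(O)c(O)c3)[C@H]2CO[Si](C(C)C)(C(C)C)C(C)C)cc1OC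
F4 | step 6 | (R)-4-benzyl-3-{(2R,3R)-3-[3,4-bis(benzyloxy)phenyl]-3-hydroxy-2-[(triisopropylsilyloxy)methyl]propanoyl}oxazolidin-2-one | O[C@@H](c1ccc(OCc2ccccc2)c(OCc2ccccc2)c1)[C@H](C(=O)N1[C@H](Cc2ccccc2)COC1=O)CO[Si](C(C)C)(C(C)C)C(C)C
F5 | step 6 | (R)-4-benzyl-3-{(2R,3R)-3-[3,4-bis(benzyloxy)phenyl]-3-(triethylsilyloxy)-2-[(triisopropylsilyloxy)methyl]propanoyl}oxazolidin-2-one | CC[Si](CC)(CC)O[C@@H](c1ccc(OCc2ccccc2)c(OCc2ccccc2)c1)[C@H](C(=O)N1[C@H](Cc2ccccc2)COC1=O)CO[Si](C(C)C)(C(C)C)C(C)C
F6 | step 6 | (2R,3R)-3-[3,4-bis(benzyloxy)phenyl]-3-(triethylsilyloxy)-2-[(triisopropylsilyloxy)methyl]propan-1-ol | CC[Si](CC)(CC)O[C@@H](c1ccc(OCc2ccccc2)c(OCc2ccccc2)c1)[C@H](CO)CO[Si](C(C)C)(C(C)C)C(C)C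
F7 | step 6 | (2R,3R)-3-[3,4-bis(benzyloxy)phenyl]-3-(triethylsilyloxy)-2-[(triisopropylsilyloxy)methyl]propanal | CC[Si](CC)(CC)O[C@@H](c1ccc(OCc2ccccc2)c(OCc2ccccc2)c1)[C@H](C=O)CO[Si](C(C)C)(C(C)C)C(C)C
F8 | step 6 | (1R,2R)-1-[3,4-bis(benzyloxy)phenyl]-1-(triethylsilyloxy)-2-[(triisopropylsilyloxy)methyl]but-3-yne | CC[Si](CC)(CC)O[C@@H](c1ccc(OCc2ccccc2)c(OCc2ccccc2)c1)[C@H](C#C)CO[Si](C(C)C)(C(C)C)C(C)C
F9 | step 9 | (1R,2R,3E)-1-[3,4-bis(benzyloxy)phenyl]-4-(3,4-dimethoxyphenyl)-3-[(triethylsilyloxy)methyl]-2-[(triisopropylsilyloxy)methyl]but-3-en-1-ol | O[C@@H](c1ccc(OCc2ccccc2)c(OCc2ccccc2)c1)[C@H](/C(CO[Si](CC)(CC)CC)=C\c1ccc(OC)c(OC)c1)CO[Si](C(C)C)(C(C)C)C(C)C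
F10 | step 9 | (2E,3R,4R)-4-[3,4-bis(benzyloxy)phenyl]-2-(3,4-dimethoxybenzylidene)-3-[(triisopropylsilyloxy)methyl]butane-1,4-diol | O[C@@H](c1ccc(OCc2ccccc2)c(OCc2ccccc2)c1)[C@H](/C(CO)=C\c1ccc(OC)c(OC)c1)CO[Si](C(C)C)(C(C)C)C(C)C
F11 | step 12 | (3R,4R,5R)-5-[3,4-bis(benzyloxy)phenyl]-3-(3,4-dimethoxybenzyl)-4-(hydroxymethyl)oxolan-3-ol | COc1ccc(C[C@]2(O)CO[C@@H](c3ccc(OCc4ccccc4)c(OCc4ccccc4)c3)[C@H]2CO)cc1OC
A1 | alternative 1 | 3-(3,4-dimethoxybenzyl)furan | COc1ccc(Cc2ccoc2)cc1OC
A2 | alternative 1 | 3,4-bis(pivaloyloxy)benzaldehyde | CC(C)(C)C(=O)Oc1ccc(C=O)cc1OC(=O)C(C)(C)C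
A3 | alternative 1 | exo-6-[3,4-bis(pivaloyloxy)phenyl]-4-(3,4-dimethoxybenzyl)-2,7-dioxabicyclo[3.2.0]hept-3-ene (enantiomer drawn) | O1[C@@H](c2ccc(OC(=O)C(C)(C)C)c(OC(=O)C(C)(C)C)c2)[C@H]2[C@@H]1OC=C2Cc1ccc(OC)c(OC)c1
A4 | alternative 2 | pinacol boronate of the 2-substituted propene bearing the C3 benzyloxymethyl and C2 silyloxy(aryl)methyl groups | C=C(B1OC(C)(C)C(C)(C)O1)[C@H](COCc1ccccc1)[C@@H](O[Si](C)(C)C(C)(C)C)c1ccc(OCc2ccccc2)c(OCc2ccccc2)c1
A5 | alternative 2 | (isopropoxydimethylsilyl)methylmagnesium chloride | CC(C)O[Si](C)(C)C[Mg]Cl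
A6 | alternative 2 | 3,4-dimethoxyphenyl trifluoromethanesulfonate | COc1ccc(OS(=O)(=O)C(F)(F)F)cc1OC
A7 | alternative 2 | tertiary pinacol boronate with C5 silylmethyl and C7 aryl arms | COc1ccc(C[C@](B2OC(C)(C)C(C)(C)O2)(C[Si](C)(C)OC(C)C)[C@H](COCc2ccccc2)[C@@H](O[Si](C)(C)C(C)(C)C)c2ccc(OCc3ccccc3)c(OCc3ccccc3)c2)cc1OC
A8 | alternative 3 | (3R,4R,5R)-4-[(tert-butyldimethylsilyloxy)methyl]-3-(3,4-dimethoxybenzyl)-5-ethynyloxolan-3-ol | COc1ccc(C[C@]2(O)CO[C@@H](C#C)[C@H]2CO[Si](C)(C)C(C)(C)C)cc1OC
A9 | alternative 3 | 2,3-bis(trimethylsilyloxy)buta-1,3-diene | C=C(O[Si](C)(C)C)C(=C)O[Si](C)(C)C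
A10 | alternative 3 | tris-silyl ether of the target (catechol bis-trimethylsilyl ether, C6 tert-butyldimethylsilyl ether) | COc1ccc(C[C@]2(O)CO[C@@H](c3ccc(O[Si](C)(C)C)c(O[Si](C)(C)C)c3)[C@H]2CO[Si](C)(C)C(C)(C)C)cc1OC
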